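(The earlier runs and the new flask are simulated with made-up constants; scatter was added.)

Each of south-west and north-east holds 1.1 M of starting material on 160 mM of free catalyst, so the charge is worth C = 6.88 turnovers of that catalyst.

common to all: starting material 1.1 M; reagent 1.98 M; free catalyst 160 mM; added ligand 97 mM

| charge | second substrate | temperature | remark | time |
|---|---|---|---|---|
| spring | 1.5 M | 31 °C | run made earlier |  |
| midnight | 1.5 M | 45 °C | run made earlier |  |
| south-west | 1.10 M | 25 °C |  | 4.0 d |
| north-east | 1.10 M | 50 °C |  | 4.0 d |

spring run (percent of the starting material charged)

| time / d | target / % |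
|---|---|
| 0.625 | 7 |
| 1.25 | 11 |
| 2.08 | 18 |
| 3.00 | 26 |
| 4.00 | 34 |
| 5.00 | 34 |

midnight run (percent of the starting material charged)

| time / h | target / % |
|---|---|
| 6.00 | 12 |
| 12.0 | 19 |
| 20.0 | 31 |
| 25.0 | 27 |
| 40.0 | 40 |

(readings scatter by 2 percentage points)



- the best flask by amount of target, in percent of the starting material charged; "all alike" if 1.5 percentage points covers them all (south-west / north-east / all alike)
- amount of target at the end, in percent of the starting material charged, south-west
- amount of target at the end, in percent of the starting material charged, north-east

First we take the main step alone: catalyst goes round at a steady pace and makes target. The spring run read 34% at 4.00 d, so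

r = target × C / time = 0.584 /d

This turnover rate, target made per catalyst charged per day, is what we carry. It is a reading and has the scatter of one. At 31 °C it gives 2.34 turnovers in 4.0 d.

Next we add temperature. The midnight run read 19% at 12.0 h, so its rate is s = 2.61 /d, and f = s/r = 4.47 over 14.0 K. We extrapolate on a logarithmic scale, since 25 °C and 50 °C both lie outside the two run temperatures:

south-west: r = 0.308 /d, so N = 1.23 turnovers, or 17.9%

north-east: r = 4.46 /d, so N = 17.8 turnovers

Then we add the rest. The north-east count is more than the charge allows, so the straight line fails there. The midnight run shows the bend: at 40.0 h it read 2.75 turnovers, fewer than the straight 4.35. South-west needs fewer turnovers than the spring run made, so its line can stand. Second substrate falls from 1.5 M to 1.10 M, but no run varied it, so we leave r unchanged.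

We commit to 17.9% for south-west. For north-east we take the 40% of the colder midnight run as a low mark, so we expect north-east to be the better flask.

The forecast gives 14% (10% to 19%) for south-west, lower than ours, and 48% (34% to 70%) for north-east. It chooses north-east: “the hotter flask clearly wins”.

The flasks give 20.6% in south-west and 49.8% in north-east, so the best is north-east.

    starting material + free catalyst ⇌ catalyst intermediate A (K = 59.0 /M, k = 0.0170 /M/min, Ea = 70.0 kJ/mol, ΔH = −64.0 kJ/mol)
    reagent + catalyst intermediate A ⇌ free catalyst + target (K = 0.210, k = 0.00390 /M/min, Ea = 89.0 kJ/mol, ΔH = 2.00 kJ/mol)
    second substrate + free catalyst ⇌ catalyst intermediate B (K = 4.10 /M, k = 0.00510 /M/min, Ea = 86.0 kJ/mol, ΔH = 3.00 kJ/mol)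
    reagent + catalyst intermediate B → free catalyst + second product (k = 0.0780 /M/min, Ea = 72.0 kJ/mol)
    free catalyst + added ligand ⇌ idle complex (K = 790 /M, k = 0.0230 /M/min, Ea = 71.0 kJ/mol, ΔH = −28.0 kJ/mol)
    target + free catalyst ⇌ isomer of the product + free catalyst, rate k6*[free catalyst]*[target] forward; the back reaction follows from the equilibrium constant (K = 1.00, k = 0.00870 /M/min, Ea = 88.0 kJ/mol, ΔH = −15.0 kJ/mol)
    (constants at 50 °C)

South-west made 1.42 turnovers to target in 4.0 d, so a round to target took 2.82 d on average, against our reckoned 3.25 d. In south-west that is far longer than the 0.33 d half-life of free catalyst by the forward step into catalyst intermediate A alone at 4.00 d, and at that time catalyst intermediate A, the resting state, holds 62.7% of the catalyst, more than free catalyst or idle complex. If the round time stretches with the reagent ratio, the neighbour of south-west with 0.79 M of reagent should make 0.565 turnovers to target; it made 0.675.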